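**Retrosynthetic overview**

1. Target 19 ⇒ hexabenzyl ester 18 by global hydrogenolysis ⇒ (2R,3R)-flavan-3-ol 16 plus 4-O-benzylsyringic acid 17 by the ester C–O bond.
2. 16 ⇒ racemic flavan-3-one 15. Both stereocentres are set together in one dynamic kinetic transfer hydrogenation, because C2 (alpha to the C3 ketone, benzylic, bonded to O1) epimerises freely.
3. 15 ⇒ silyl enol ether 14 ⇒ [3+3] disconnection of ring C at C3–C4 and O1–C8a into the alpha-silyloxy aryl ketone 12 (ring B, C2, C3, O1, O3) and the ortho-bromobenzyl bromide 5 (ring A, C4, C8a).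
4. Enabling feature: with C2 at the ketone level, O1–C2–C3 is one ambident enolate (C3 as carbon nucleophile, then O1 as oxygen nucleophile). It matches the 1,3-dielectrophile formed by benzylic C4–Br and aryl C8a–Br, which sit ortho to each other on ring A. O3 is silyl-capped so only O1 can close the ring; the extra oxidation level at C2/C3 is removed in steps 9 and 10.
5. Ring order: rings A and B and the acyl ring are bought as arenes (1, 6, 17); ring C is the only ring made, in step 8.

Key step: step 8

Assumption: the sense of induction in step 10 is assigned by the usual model for ruthenium/TsDPEN transfer hydrogenation, with C2 and its aryl group taking the place of the aryl substituent of an aryl ketone, so the (R,R) catalyst is expected to give the (3R) carbinol; if the sense were opposite, the (S,S) catalyst would be used.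

**Route**

Step 1
Reactants: 1 5-bromobenzene-1,3-diol
Product: 2 1,3-bis(benzyloxy)-5-bromobenzene
Conditions: BnBr (2.3 equiv), K2CO3, DMF, 60 °C
Reagents that add atoms: benzyl bromide, BrCc1ccccc1
Why: Williamson ether synthesis (SN2 of the two phenoxides on benzyl bromide); benzyl is chosen because it is removed at the end without touching the two aryl methyl ethers of the acyl part.

Step 2
Reactants: 2 1,3-bis(benzyloxy)-5-bromobenzene
Product: 3 2,4-bis(benzyloxy)-6-bromobenzaldehyde
Conditions: POCl3, DMF, 0 → 80 °C; then H2O, 0 → 25 °C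
Reagents that add atoms: N,N-dimethylformamide, CN(C)C=O; water, O
Why: Vilsmeier–Haack formylation, in which the chloroiminium ion should attack the position ortho/para to both benzyloxy groups next to bromine rather than the more hindered position between the two benzyloxy groups, as is usual for 1-bromo-3,5-dialkoxybenzenes; any symmetric isomer is removed by crystallisation.

Step 3
Reactants: 3 2,4-bis(benzyloxy)-6-bromobenzaldehyde
Product: 4 [2,4-bis(benzyloxy)-6-bromophenyl]methanol
Conditions: NaBH4, THF/MeOH, 0 °C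
Reagents that add atoms: none
Why: borohydride reduction of the aldehyde, to which the aryl bromide and the benzyl ethers are inert.

Step 4
Reactants: 4 [2,4-bis(benzyloxy)-6-bromophenyl]methanol
Product: 5 1,5-bis(benzyloxy)-3-bromo-2-(bromomethyl)benzene
Conditions: PBr3 (0.4 equiv), Et2O, 0 °C; used at once as a cold THF solution
Reagents that add atoms: phosphorus tribromide, BrP(Br)Br
Why: bromination of the benzylic alcohol through its phosphite ester (SN2); the ortho bromine tempers ionisation of this alkoxy-activated benzylic bromide, which is not stored.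

Step 5
Reactants: 6 3,4,5-tris(benzyloxy)benzoic acid
Product: 7 3,4,5-tris(benzyloxy)benzoyl chloride
Conditions: (COCl)2, DMF (cat.), CH2Cl2, 0 → 25 °C
Reagents that add atoms: oxalyl chloride, ClC(=O)C(=O)Cl
Why: acid chloride formation through the Vilsmeier-type chloroiminium catalyst, neutral enough for the benzyl ethers.

Step 6
Reactants: 7 3,4,5-tris(benzyloxy)benzoyl chloride; 8 tris(trimethylsilyloxy)ethene
Product: 11 2-hydroxy-1-[3,4,5-tris(benzyloxy)phenyl]ethan-1-one, via silylated acylation adduct 9 (not isolated), via hydroxy keto acid 10 (not isolated)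
Conditions: 8 (2 equiv), SnCl4 (2 mol %), CH2Cl2, 25 °C; then 0.6 M HCl, dioxane, 90 °C
Reagents that add atoms: none
Why: C-acylation of the ketene tris(silyl) acetal by the acid chloride, followed by acid hydrolysis of the silyl groups and decarboxylation of the beta-keto acid, is the established one-flask conversion of acid chlorides into hydroxymethyl ketones.

Step 7
Reactants: 11 2-hydroxy-1-[3,4,5-tris(benzyloxy)phenyl]ethan-1-one
Product: 12 1-[3,4,5-tris(benzyloxy)phenyl]-2-{[tri(propan-2-yl)silyl]oxy}ethan-1-one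
Conditions: TIPSCl, imidazole, DMF, 25 °C
Reagents that add atoms: chlorotri(propan-2-yl)silane, CC(C)[Si](Cl)(C(C)C)C(C)C
Why: imidazole-promoted silylation of the primary alcohol; the bulky triisopropylsilyl group caps O3 and resists O-to-O silyl migration in the enolates of step 8.

Step 8
Reactants: 12 1-[3,4,5-tris(benzyloxy)phenyl]-2-{[tri(propan-2-yl)silyl]oxy}ethan-1-one; 5 1,5-bis(benzyloxy)-3-bromo-2-(bromomethyl)benzene
Product: 14 {[5,7-bis(benzyloxy)-2-[3,4,5-tris(benzyloxy)phenyl]-4H-chromen-3-yl]oxy}tri(propan-2-yl)silane, via benzylated ketone 13 (not isolated)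
Conditions: KN(SiMe3)2 (1.0 equiv), THF, −78 °C; 5 (1.0 equiv), −78 → 0 °C; then KOtBu (1.1 equiv), CuI (10 mol %), 1,10-phenanthroline (20 mol %), dioxane, 90 °C; one flask, no work-up between the stages
Reagents that add atoms: none
Why: KN(SiMe3)2 converts 12 into its potassium enolate, whose carbon C3 displaces the benzylic bromide of 5 (SN2) to form the C3–C4 bond (13); KOtBu then regenerates the now fully substituted enolate, monovalent copper inserts into the aryl C8a–Br bond to give a trivalent copper aryl, and C–O reductive elimination from the copper enolate forms the O1–C8a bond. The closest known reaction type is the copper-catalysed domino C-benzylation/intramolecular O-arylation of beta-dicarbonyl enolates with 2-bromobenzyl bromides to 4H-chromenes, together with the copper-catalysed intramolecular O-arylation of simple ketone enolates known from benzofuran synthesis. Ring C, the only ring formed, closes as a six-membered enolate O-arylation (attack of O1 on the aryl carbon, formally 6-exo). No stereocentre leaves the step: the C3 stereocentre of 13 and both enolate geometries, which interconvert by proton exchange with tert-butanol, are funnelled into the single achiral enol ether 14. The step needs C- rather than O-benzylation, O- rather than C-arylation and six- rather than five-membered closure; these are secured by the soft benzylic bromide and the single enolisable position of 12 (the other side of the ketone is aryl), by the preference of copper for O-arylation of a hindered enolate whose C-arylation would build a quaternary centre in an indane, and by the silyl cap on O3, which leaves O1 as the only oxygen nucleophile.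

Step 9
Reactants: 14 {[5,7-bis(benzyloxy)-2-[3,4,5-tris(benzyloxy)phenyl]-4H-chromen-3-yl]oxy}tri(propan-2-yl)silane
Product: 15 (±)-5,7-bis(benzyloxy)-2-[3,4,5-tris(benzyloxy)phenyl]chroman-3-one
Conditions: Bu4NF (1.1 equiv), AcOH (1.5 equiv), THF, 0 °C, degassed
Reagents that add atoms: none
Why: fluoride cleaves the O–Si bond of the silyl enol ether and acetic acid protonates the released enolate at C2, which gives the ketone without opening ring C; C2 forms as a racemate, which is what step 10 needs.

Step 10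
Reactants: 15 (±)-5,7-bis(benzyloxy)-2-[3,4,5-tris(benzyloxy)phenyl]chroman-3-one
Product: 16 (2R,3R)-5,7-bis(benzyloxy)-2-[3,4,5-tris(benzyloxy)phenyl]chroman-3-ol
Conditions: RuCl[(R,R)-TsNCH(Ph)CH(Ph)NH2](p-cymene) (2 mol %), HCO2H/Et3N (5:2), CH2Cl2, 35 °C
Reagents that add atoms: none
Why: Noyori–Ikariya asymmetric transfer hydrogenation with dynamic kinetic resolution, in which C2–H (alpha to the ketone, benzylic and alpha-aryloxy, comparable to the C–H of benzoin that racemises in this medium) epimerises through the enol while the chiral divalent ruthenium hydride reduces the (2R) ketone fast from the C3 face anti to the 2-aryl group, so the catalyst selects C2 (R) from the equilibrating pair and C3 (R) is set cis to it by catalyst and substrate together.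

Step 11
Reactants: 16 (2R,3R)-5,7-bis(benzyloxy)-2-[3,4,5-tris(benzyloxy)phenyl]chroman-3-ol; 17 4-(benzyloxy)-3,5-dimethoxybenzoic acid
Product: 18 (2R,3R)-5,7-bis(benzyloxy)-2-[3,4,5-tris(benzyloxy)phenyl]chroman-3-yl 4-(benzyloxy)-3,5-dimethoxybenzoate
Conditions: DCC, DMAP (cat.), CH2Cl2, 0 → 25 °C
Reagents that add atoms: none
Why: Steglich esterification of the axial 3-hydroxyl, the standard way to acylate benzylated epi-series flavan-3-ols with benzylated gallic acids; acylation at oxygen leaves both stereocentres untouched.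

Step 12
Reactants: 18 (2R,3R)-5,7-bis(benzyloxy)-2-[3,4,5-tris(benzyloxy)phenyl]chroman-3-yl 4-(benzyloxy)-3,5-dimethoxybenzoate
Product: 19 epigallocatechin 3-O-(3,5-di-O-methylgallate), (2R,3R)-5,7-dihydroxy-2-(3,4,5-trihydroxyphenyl)chroman-3-yl 4-hydroxy-3,5-dimethoxybenzoate
Conditions: H2 (1 atm), Pd(OH)2/C, THF/MeOH (1:1), 25 °C
Reagents that add atoms: none
Why: hydrogenolysis of all six benzyl ethers, under which the aryl methyl ethers, the benzoate ester and the C2–O1 bond of ring C should survive as they do in debenzylations of galloylated catechins, so neither stereocentre is touched.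

**Compound list**

1 | 5-bromobenzene-1,3-diol | Oc1cc(O)cc(Br)c1 | starting material
2 | 1,3-bis(benzyloxy)-5-bromobenzene | Brc1cc(OCc2ccccc2)cc(OCc2ccccc2)c1 | intermediate
3 | 2,4-bis(benzyloxy)-6-bromobenzaldehyde | O=Cc1c(Br)cc(OCc2ccccc2)cc1OCc1ccccc1 | intermediate
4 | [2,4-bis(benzyloxy)-6-bromophenyl]methanol | OCc1c(Br)cc(OCc2ccccc2)cc1OCc1ccccc1 | intermediate
5 | 1,5-bis(benzyloxy)-3-bromo-2-(bromomethyl)benzene | BrCc1c(Br)cc(OCc2ccccc2)cc1OCc1ccccc1 | intermediate
6 | 3,4,5-tris(benzyloxy)benzoic acid | OC(=O)c1cc(OCc2ccccc2)c(OCc2ccccc2)c(OCc2ccccc2)c1 | starting material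
7 | 3,4,5-tris(benzyloxy)benzoyl chloride | ClC(=O)c1cc(OCc2ccccc2)c(OCc2ccccc2)c(OCc2ccccc2)c1 | intermediate
8 | tris(trimethylsilyloxy)ethene | C[Si](C)(C)OC=C(O[Si](C)(C)C)O[Si](C)(C)C | starting material
9 | trimethylsilyl 3-oxo-3-[3,4,5-tris(benzyloxy)phenyl]-2-(trimethylsilyloxy)propanoate (racemic) | C[Si](C)(C)OC(C(=O)O[Si](C)(C)C)C(=O)c1cc(OCc2ccccc2)c(OCc2ccccc2)c(OCc2ccccc2)c1 | intermediate (not isolated)
10 | 2-hydroxy-3-oxo-3-[3,4,5-tris(benzyloxy)phenyl]propanoic acid (racemic) | OC(C(=O)O)C(=O)c1cc(OCc2ccccc2)c(OCc2ccccc2)c(OCc2ccccc2)c1 | intermediate (not isolated)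
11 | 2-hydroxy-1-[3,4,5-tris(benzyloxy)phenyl]ethan-1-one | OCC(=O)c1cc(OCc2ccccc2)c(OCc2ccccc2)c(OCc2ccccc2)c1 | intermediate
12 | 1-[3,4,5-tris(benzyloxy)phenyl]-2-{[tri(propan-2-yl)silyl]oxy}ethan-1-one | CC(C)[Si](OCC(=O)c1cc(OCc2ccccc2)c(OCc2ccccc2)c(OCc2ccccc2)c1)(C(C)C)C(C)C | intermediate
13 | 3-[2,4-bis(benzyloxy)-6-bromophenyl]-1-[3,4,5-tris(benzyloxy)phenyl]-2-{[tri(propan-2-yl)silyl]oxy}propan-1-one (racemic) | CC(C)[Si](OC(Cc1c(Br)cc(OCc2ccccc2)cc1OCc1ccccc1)C(=O)c1cc(OCc2ccccc2)c(OCc2ccccc2)c(OCc2ccccc2)c1)(C(C)C)C(C)C | intermediate (not isolated)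
14 | {[5,7-bis(benzyloxy)-2-[3,4,5-tris(benzyloxy)phenyl]-4H-chromen-3-yl]oxy}tri(propan-2-yl)silane | CC(C)[Si](OC1=C(c2cc(OCc3ccccc3)c(OCc3ccccc3)c(OCc3ccccc3)c2)Oc2cc(OCc3ccccc3)cc(OCc3ccccc3)c2C1)(C(C)C)C(C)C | intermediate
15 | (±)-5,7-bis(benzyloxy)-2-[3,4,5-tris(benzyloxy)phenyl]chroman-3-one | O=C1Cc2c(OCc3ccccc3)cc(OCc3ccccc3)cc2OC1c1cc(OCc2ccccc2)c(OCc2ccccc2)c(OCc2ccccc2)c1 | intermediate
16 | (2R,3R)-5,7-bis(benzyloxy)-2-[3,4,5-tris(benzyloxy)phenyl]chroman-3-ol | O[C@@H]1Cc2c(OCc3ccccc3)cc(OCc3ccccc3)cc2O[C@@H]1c1cc(OCc2ccccc2)c(OCc2ccccc2)c(OCc2ccccc2)c1 | intermediate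
17 | 4-(benzyloxy)-3,5-dimethoxybenzoic acid | COc1cc(C(=O)O)cc(OC)c1OCc1ccccc1 | starting material
18 | (2R,3R)-5,7-bis(benzyloxy)-2-[3,4,5-tris(benzyloxy)phenyl]chroman-3-yl 4-(benzyloxy)-3,5-dimethoxybenzoate | COc1cc(C(=O)O[C@@H]2Cc3c(OCc4ccccc4)cc(OCc4ccccc4)cc3O[C@@H]2c2cc(OCc3ccccc3)c(OCc3ccccc3)c(OCc3ccccc3)c2)cc(OC)c1OCc1ccccc1 | intermediate
19 | epigallocatechin 3-O-(3,5-di-O-methylgallate) | COc1cc(C(=O)O[C@@H]2Cc3c(O)cc(O)cc3O[C@@H]2c2cc(O)c(O)c(O)c2)cc(OC)c1O | target

**Count and risks**

Total step count: 12. Longest linear sequence: 9 steps (steps 1, 2, 3, 4, 8, 9, 10, 11, 12).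

Step 8 (key step). What may go wrong: O- instead of C-benzylation of the first enolate, a 1,4-silyl shift in the hot second enolate, or debromination and stalling of the copper cycle before C–O reductive elimination. The fallback sets out from 13, isolated by stopping step 8 after the alkylation stage, and comes back at 15. NaBH4 (THF/MeOH, 0 °C) reduces the ketone to 3-[2,4-bis(benzyloxy)-6-bromophenyl]-1-[3,4,5-tris(benzyloxy)phenyl]-2-{[tri(propan-2-yl)silyl]oxy}propan-1-ol F1, a diastereomer mixture whose composition does not matter. Palladium-catalysed intramolecular aryl etherification of this secondary alcohol (Pd(OAc)2, 2-(di-tert-butylphosphino)-1,1'-binaphthyl, Cs2CO3, toluene, 80 °C) closes ring C through an alkoxide instead of an enolate, O3 again being capped, to {[5,7-bis(benzyloxy)-2-[3,4,5-tris(benzyloxy)phenyl]chroman-3-yl]oxy}tri(propan-2-yl)silane F2. Bu4NF in THF then frees 5,7-bis(benzyloxy)-2-[3,4,5-tris(benzyloxy)phenyl]chroman-3-ol F3 as a stereoisomer mixture, and Dess–Martin periodinane oxidises all isomers to the one ketone 15, from which step 10 proceeds unchanged.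

Step 10. What may go wrong: reduction outrunning epimerisation at C2 so that the resolution is not dynamic, weak enantioface discrimination at a ketone with no directly attached aryl group, or partial formation of the trans alcohol. The fallback sets out from 15 and comes back at 16. LiBH(s-Bu)3 (THF, −78 °C) should add hydride anti to the 2-aryl group, the known outcome for flavan-3-ones, and give racemic cis-5,7-bis(benzyloxy)-2-[3,4,5-tris(benzyloxy)phenyl]chroman-3-ol F4. Preparative chromatography on a chiral stationary phase separates 16 from (2S,3S)-5,7-bis(benzyloxy)-2-[3,4,5-tris(benzyloxy)phenyl]chroman-3-ol F5, and F5 is oxidised with Dess–Martin periodinane back to 15, which racemises with Et3N and is recycled.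

Step 4. What may go wrong: ionisation of the alkoxy-activated benzylic bromide and self-alkylation of the electron-rich ring before it can be used. The fallback sets out from 4 and 12 and comes back at 13, avoiding any benzylic halide. Me3SiOTf/Et3N (CH2Cl2, 0 °C) converts 12 into trimethyl({1-[3,4,5-tris(benzyloxy)phenyl]-2-{[tri(propan-2-yl)silyl]oxy}ethenyl}oxy)silane F6. Bi(OTf)3 (5 mol %, CH2Cl2, 0 °C) then ionises the benzylic alcohol 4 only in the presence of this enol ether, a Lewis acid-catalysed SN1 benzylation of a silyl enol ether by a pi-activated benzylic alcohol, to give 13. Ketone 13 is then cyclised to 14 under the second-stage conditions of step 8 (KOtBu, CuI, 1,10-phenanthroline, dioxane, 90 °C).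

**Further compounds**

F1 | step 8 | 3-[2,4-bis(benzyloxy)-6-bromophenyl]-1-[3,4,5-tris(benzyloxy)phenyl]-2-{[tri(propan-2-yl)silyl]oxy}propan-1-ol (mixture of stereoisomers) | CC(C)[Si](OC(Cc1c(Br)cc(OCc2ccccc2)cc1OCc1ccccc1)C(O)c1cc(OCc2ccccc2)c(OCc2ccccc2)c(OCc2ccccc2)c1)(C(C)C)C(C)C
F2 | step 8 | {[5,7-bis(benzyloxy)-2-[3,4,5-tris(benzyloxy)phenyl]chroman-3-yl]oxy}tri(propan-2-yl)silane (mixture of stereoisomers) | CC(C)[Si](OC1Cc2c(OCc3ccccc3)cc(OCc3ccccc3)cc2OC1c1cc(OCc2ccccc2)c(OCc2ccccc2)c(OCc2ccccc2)c1)(C(C)C)C(C)C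
F3 | step 8 | 5,7-bis(benzyloxy)-2-[3,4,5-tris(benzyloxy)phenyl]chroman-3-ol (mixture of stereoisomers) | OC1Cc2c(OCc3ccccc3)cc(OCc3ccccc3)cc2OC1c1cc(OCc2ccccc2)c(OCc2ccccc2)c(OCc2ccccc2)c1
F4 | step 10 | racemic cis-5,7-bis(benzyloxy)-2-[3,4,5-tris(benzyloxy)phenyl]chroman-3-ol (both enantiomers) | O[C@@H]1Cc2c(OCc3ccccc3)cc(OCc3ccccc3)cc2O[C@@H]1c1cc(OCc2ccccc2)c(OCc2ccccc2)c(OCc2ccccc2)c1.O[C@H]1Cc2c(OCc3ccccc3)cc(OCc3ccccc3)cc2O[C@H]1c1cc(OCc2ccccc2)c(OCc2ccccc2)c(OCc2ccccc2)c1
F5 | step 10 | (2S,3S)-5,7-bis(benzyloxy)-2-[3,4,5-tris(benzyloxy)phenyl]chroman-3-ol | O[C@H]1Cc2c(OCc3ccccc3)cc(OCc3ccccc3)cc2O[C@H]1c1cc(OCc2ccccc2)c(OCc2ccccc2)c(OCc2ccccc2)c1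
F6 | step 4 | trimethyl({1-[3,4,5-tris(benzyloxy)phenyl]-2-{[tri(propan-2-yl)silyl]oxy}ethenyl}oxy)silane | C[Si](C)(C)OC(=CO[Si](C(C)C)(C(C)C)C(C)C)c1cc(OCc2ccccc2)c(OCc2ccccc2)c(OCc2ccccc2)c1
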